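The two benzene-ring bromines are not introduced by substitution; they are carried in. C7a, C7, C6 and C5 of the indole, together with N1 and the bromines on C7 and C5, correspond to C3, C4, C5 and C6 of 4,6-dibromopyridazin-3-amine, so only C3a and C4 must be added, and a terminal alkyne held on nitrogen by a two-carbon chain (future C2 and C3) supplies them. One thermal operation, [4+2] addition of that alkyne across the diazine followed by extrusion of N2, closes the five-membered ring (C3a–C7a) and creates the benzene ring (C4–C5). The precursor is the N-acetyl-N-(but-3-ynyl) derivative of the dibromoaminopyridazine; deacetylation, dehydrogenation and C3 bromination then finish.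

Key step: step 4

Remark on the chemistry: the acetyl group is kept on nitrogen because it makes the N–H acidic enough for alkylation and removes the donor effect of nitrogen on the diazine; the target has no stereocentre, and the transient cycloadduct is racemic, so its SMILES carries no descriptors.

Step 1
Reactants: 1 6-bromopyridazin-3-amine
Product: 2 4,6-dibromopyridazin-3-amine
Conditions: Br2 (1.1 equiv), NaHCO3, MeOH, 0 °C to rt
Reagents that add atoms: bromine, BrBr
Why: Electrophilic aromatic bromination, in which the amino group activates the otherwise electron-poor diazine and directs the electrophile to the adjacent C4 (C5 is meta to the donor), while NaHCO3 takes up HBr so that the amine is not protonated and deactivated.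

Step 2
Reactants: 2 4,6-dibromopyridazin-3-amine
Product: 3 N-(4,6-dibromopyridazin-3-yl)acetamide
Conditions: Ac2O, AcOH, 100 °C
Reagents that add atoms: acetic anhydride, CC(=O)OC(C)=O
Why: N-acetylation (nucleophilic acyl substitution) of a weakly nucleophilic heteroarylamine, for which hot anhydride is used, and the same electron deficiency together with the ortho bromine should disfavour a second acylation.

Step 3
Reactants: 3 N-(4,6-dibromopyridazin-3-yl)acetamide; 4 but-3-yn-1-ol
Product: 5 N-(but-3-yn-1-yl)-N-(4,6-dibromopyridazin-3-yl)acetamide
Conditions: PPh3, DIAD, THF, 0 °C to rt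
Reagents that add atoms: none
Why: Mitsunobu N-alkylation, in which the acetamide N–H, acidified by the dibromodiazine ring, protonates the PPh3/DIAD betaine and its conjugate base displaces the oxyphosphonium derivative of the primary alcohol by SN2, the alkyne and both C–Br bonds being inert under these neutral conditions.

Step 4
Reactants: 5 N-(but-3-yn-1-yl)-N-(4,6-dibromopyridazin-3-yl)acetamide
Product: 7 1-acetyl-5,7-dibromoindoline, via azo-bridged cycloadduct 6 (not isolated)
Conditions: 1,3,5-triisopropylbenzene (0.02 M, degassed), Ar, 230 °C
Reagents that add atoms: none
Why: The tethered alkyne acts as the 2π partner and C3 to C6 of the electron-poor 1,2-diazine as the 4π partner in an intramolecular inverse-electron-demand Diels–Alder reaction that gives the azo-bridged adduct 6, which at once loses N2 by retro-Diels–Alder cycloreversion, so the carbocycle emerges at the arene oxidation level without any separate aromatisation step. The closest known reaction type is the thermal intramolecular alkyne–pyridazine cycloaddition of N-acyl 3-(alkynylamino)pyridazines to N-acylindolines, which proceeds at this temperature for 6-halo substrates. The five-membered ring closes through the C3a–C7a bond in a 5-exo-dig sense inside the cycloaddition, and the six-membered carbocycle is formed by the two new bonds C3a–C7a and C4–C5 and is kept when the N=N bridge departs. No stereocentre is created in 7, since the two bridgehead centres of racemic 6 are flattened on loss of N2. The step needs one regiochemical outcome and a preference for cycloaddition over decomposition: the two-carbon chain on nitrogen lets the internal alkyne carbon reach only C3 and therefore sends the terminal CH to C6, which fixes the bromines at C5 and C7, while the N-acetyl group cancels the donor effect of nitrogen, the two bromines lower the diazine LUMO, the C4 bromine twists the amide so that the butynyl arm lies over the ring face, and high dilution in degassed solvent suppresses intermolecular alkyne reactions.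

Step 5
Reactants: 7 1-acetyl-5,7-dibromoindoline
Product: 8 5,7-dibromoindoline
Conditions: 6 M HCl, EtOH, reflux; basic work-up
Reagents that add atoms: none
Why: Acid-catalysed amide hydrolysis, in which the N-acetyl group, twisted out of conjugation by the C7 bromine, should be cleaved by hot aqueous acid while the aryl bromides and the indoline ring are unaffected.

Step 6
Reactants: 8 5,7-dibromoindoline
Product: 9 5,7-dibromoindole
Conditions: DDQ (1.1 equiv), toluene, rt
Reagents that add atoms: none
Why: Quinone dehydrogenation (hydride abstraction from C2 next to nitrogen, then proton loss and tautomerisation) is driven by formation of the aromatic pyrrole ring and leaves the C–Br bonds alone.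

Step 7
Reactants: 9 5,7-dibromoindole
Product: 10 3,5,7-tribromoindole
Conditions: NBS (1.0 equiv), DMF, 0 °C, dark
Reagents that add atoms: N-bromosuccinimide, O=C1CCC(=O)N1Br
Why: Electrophilic aromatic substitution at C3, by far the most nucleophilic position of the indole since the benzene ring is deactivated by its two bromines, so one equivalent of NBS at low temperature should deliver the 3-bromide selectively.

Compound list
1 | 6-bromopyridazin-3-amine | Nc1ccc(Br)nn1 | starting material
2 | 4,6-dibromopyridazin-3-amine | Nc1nnc(Br)cc1Br | intermediate
3 | N-(4,6-dibromopyridazin-3-yl)acetamide | CC(=O)Nc1nnc(Br)cc1Br | intermediate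
4 | but-3-yn-1-ol | C#CCCO | starting material
5 | N-(but-3-yn-1-yl)-N-(4,6-dibromopyridazin-3-yl)acetamide | CC(=O)N(CCC#C)c1nnc(Br)cc1Br | intermediate
6 | azo-bridged cycloadduct, 1-acetyl-5,7-dibromo-2,3,5,7a-tetrahydro-5,7a-epidiazenoindole (N=N bridge from C5 to C7a, double bonds C3a=C4 and C6=C7; racemic, not isolated) | CC(=O)N1CCC2=CC3(Br)C=C(Br)C21N=N3 | intermediate
7 | 1-acetyl-5,7-dibromoindoline | CC(=O)N1CCc2cc(Br)cc(Br)c21 | intermediate
8 | 5,7-dibromoindoline | Brc1cc(Br)c2NCCc2c1 | intermediate
9 | 5,7-dibromoindole | Brc1cc(Br)c2[nH]ccc2c1 | intermediate
10 | 3,5,7-tribromoindole | Brc1cc(Br)c2[nH]cc(Br)c2c1 | target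

Total step count: 7 (6 if 4,6-dibromopyridazin-3-amine (2) is purchased instead of made).
Longest linear sequence: 7 steps, from 1 to 10; but-3-yn-1-ol (4) enters in step 3.

Steps most likely to fail

Step 4 (cycloaddition with N2 loss). The cycloaddition may be slowed by crowding around the amide nitrogen from the C4 bromine. At 230 °C, oligomerisation of the terminal alkyne and slow loss of bromine could then overtake ring formation. The fallback keeps the diazine cycloaddition but runs it on the less hindered substrate without the C4 bromine and adds the C7 bromine afterwards by electrophilic substitution. It sets out from 6-bromopyridazin-3-amine (1) and comes back to the route at 5,7-dibromoindoline (8). Compound 1 is acetylated (Ac2O, 100 °C) to N-(6-bromopyridazin-3-yl)acetamide F1. This is alkylated with but-3-yn-1-ol (4) under Mitsunobu conditions (PPh3, DIAD, THF) to N-(but-3-yn-1-yl)-N-(6-bromopyridazin-3-yl)acetamide F2. Heating in 1,3,5-triisopropylbenzene at 230 °C should pass through 1-acetyl-5-bromo-2,3,5,7a-tetrahydro-5,7a-epidiazenoindole F3 (not isolated) and give 1-acetyl-5-bromoindoline F4. Hot 6 M HCl in EtOH then gives 5-bromoindoline F5. Bromination with Br2 in AcOH, the para position being blocked, should go ortho to nitrogen at C7 and give 8.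

Step 3 (Mitsunobu alkylation). Alkylation may stray to the amide oxygen or to ring nitrogen N2 because the exocyclic nitrogen is flanked by the C4 bromine. The hindered amide may also react so slowly that the activated alcohol is consumed by the hydrazide. The fallback makes the exocyclic C–N bond by nucleophilic aromatic substitution with the ready-made butynylamine and brominates and acetylates afterwards. It sets out from but-3-yn-1-ol (4) and comes back at precursor 5. Alcohol 4 is converted by a Mitsunobu reaction with phthalimide into 2-(but-3-yn-1-yl)isoindoline-1,3-dione F6 and then by hydrazinolysis (N2H4·H2O, EtOH) into but-3-yn-1-amine F7, which can also be bought. The amine displaces one bromide of purchased 3,6-dibromopyridazine F8 (K2CO3, DMSO, 90 °C) to give 6-bromo-N-(but-3-yn-1-yl)pyridazin-3-amine F9. NBS in MeCN at 0 °C should brominate ortho to the amino group and give 4,6-dibromo-N-(but-3-yn-1-yl)pyridazin-3-amine F10. N-acetylation (LiHMDS then AcCl in THF, or Ac2O with DMAP at 100 °C) gives 5.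

Step 7 (C3 bromination). A second bromination at C2 may occur, or traces of HBr may oligomerise the N–H 3-bromoindole while it forms and during isolation. The fallback brominates an N-sulfonyl indole and unmasks the nitrogen under basic conditions, in which 3-bromoindoles are stable. It sets out from 5,7-dibromoindole (9) and comes back at target 10. Compound 9 is N-tosylated (NaH, TsCl, DMF) to 5,7-dibromo-1-tosylindole F11. Br2 in CH2Cl2 should give 3,5,7-tribromo-1-tosylindole F12 by addition across C2=C3 and loss of HBr. NaOH in MeOH/THF at 50 °C then removes the sulfonyl group to give 10.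

Further compounds
F1 | step 4 | N-(6-bromopyridazin-3-yl)acetamide | CC(=O)Nc1ccc(Br)nn1
F2 | step 4 | N-(but-3-yn-1-yl)-N-(6-bromopyridazin-3-yl)acetamide | CC(=O)N(CCC#C)c1ccc(Br)nn1
F3 | step 4 | 1-acetyl-5-bromo-2,3,5,7a-tetrahydro-5,7a-epidiazenoindole | CC(=O)N1CCC2=CC3(Br)C=CC21N=N3
F4 | step 4 | 1-acetyl-5-bromoindoline | CC(=O)N1CCc2cc(Br)ccc21
F5 | step 4 | 5-bromoindoline | Brc1ccc2NCCc2c1
F6 | step 3 | 2-(but-3-yn-1-yl)isoindoline-1,3-dione | O=C1N(CCC#C)C(=O)c2ccccc12
F7 | step 3 | but-3-yn-1-amine | NCCC#C
F8 | step 3 | 3,6-dibromopyridazine | Brc1ccc(Br)nn1
F9 | step 3 | 6-bromo-N-(but-3-yn-1-yl)pyridazin-3-amine | C#CCCNc1ccc(Br)nn1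
F10 | step 3 | 4,6-dibromo-N-(but-3-yn-1-yl)pyridazin-3-amine | C#CCCNc1nnc(Br)cc1Br
F11 | step 7 | 5,7-dibromo-1-tosylindole | Cc1ccc(cc1)S(=O)(=O)n1ccc2cc(Br)cc(Br)c21
F12 | step 7 | 3,5,7-tribromo-1-tosylindole | Cc1ccc(cc1)S(=O)(=O)n1cc(Br)c2cc(Br)cc(Br)c21
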